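**Retrosynthetic overview**
- The target comes from hexa-O-silyl diketone by desilylation. The C3 aroyl C=O comes from oxidation of a C3 α-hydroxybenzyl group. That carbinol carbon is the only stereocentre that is bought, in (S)-4-hydroxymandelic acid.
- Only one ring is built (C1–C2–C3–C4–C4a–C8a). The C1–C8a bond forms by 365 nm conrotatory 6π closure of an (E,E)-2-aroyl-3-(hydroxybenzyl)-1,4-diaryl-1,3-diene. A suprafacial [1,5]-H shift from C8a to C2 follows, and C1 and C2 are set cis in this one operation.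
- The diene comes from a C2–C3 Stille coupling of a (Z)-α-bromochalcone (from licochalcone B) with a (Z)-α-stannyl allylic alcohol.
- The stannane comes from OH-directed trans-hydrostannation of a diaryl propargylic alcohol. That alcohol comes from Sonogashira coupling of an aryl bromide (Dakin oxidation of 5-bromo-o-vanillin) with the alkyne made from the mandelate (ester, aldehyde, alkyne).
- All four benzene rings are bought. The carbocycle is closed third from last.

Assumption and conventions: 1, 5 and 9 are taken as catalogue compounds; locants C1–C8a are those of the dihydronaphthalene of the target; TBS = tert-butyldimethylsilyl, TBSO = its oxy group, TES = triethylsilyl.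

**Step 1**
Reactants: 1 5-bromo-2-hydroxy-3-methoxybenzaldehyde
Product: 3 5-bromo-3-methoxybenzene-1,2-diol, via aryl formate 2 (not isolated)
Conditions: 30% H2O2, NaOH, H2O, 0 °C to rt; then HCl
Reagents that add atoms: hydrogen peroxide, OO
Why: Dakin oxidation, in which hydroperoxide adds to the ortho-hydroxy aldehyde, aryl migration gives the formate, and this is saponified in situ, so CHO becomes OH and the 3-methoxy-4,5-dioxygenated aryl bromide pattern is fixed without any regiochemical choice.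

**Step 2**
Reactants: 3 5-bromo-3-methoxybenzene-1,2-diol
Product: 4 5-bromo-1,2-bis(TBSO)-3-methoxybenzene
Conditions: TBSCl (2.3 equiv), imidazole, DMF, rt
Reagents that add atoms: tert-butyldimethylsilyl chloride, CC(C)(C)[Si](C)(C)Cl
Why: Imidazole-promoted O-silylation of both phenols, which also places a bulky group next to the ring position that must not cyclise in step 12.

**Step 3**
Reactants: 5 licochalcone B, (E)-3-(3,4-dihydroxy-2-methoxyphenyl)-1-(4-hydroxyphenyl)prop-2-en-1-one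
Product: 6 tris-O-TBS licochalcone B
Conditions: TBSCl (3.5 equiv), imidazole, DMF, rt
Reagents that add atoms: tert-butyldimethylsilyl chloride, CC(C)(C)[Si](C)(C)Cl
Why: Imidazole-promoted O-silylation of all three phenols under conditions that leave the enone untouched.

**Step 4**
Reactants: 6 tris-O-TBS licochalcone B
Product: 8 (Z)-3-[3,4-bis(TBSO)-2-methoxyphenyl]-2-bromo-1-[4-(TBSO)phenyl]prop-2-en-1-one, via chalcone dibromide 7 (not isolated)
Conditions: Br2 (1.0 equiv), CH2Cl2, −78 °C; then Et3N, −78 °C to rt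
Reagents that add atoms: bromine, BrBr
Why: Electrophilic bromination of the electron-rich styrenyl C=C, then E1cB dehydrobromination to the thermodynamically preferred (Z)-α-bromoenone, in which aryl and Br are cis and aryl and aroyl are trans, the geometry that step 11 carries into the diene.

**Step 5**
Reactants: 9 (S)-4-hydroxymandelic acid
Product: 10 methyl (S)-4-hydroxymandelate
Conditions: MeI, KHCO3, DMF, rt
Reagents that add atoms: iodomethane, CI
Why: SN2 O-alkylation of the carboxylate, with bicarbonate too weak to deprotonate the phenol or the α-C–H, so the bought stereocentre is untouched and acidic, ionising esterification conditions are avoided.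

**Step 6**
Reactants: 10 methyl (S)-4-hydroxymandelate
Product: 12 methyl (S)-2-[4-(TBSO)phenyl]-2-(triethylsilyloxy)acetate, via phenol TBS ether 11 (not isolated)
Conditions: TBSCl (1.05 equiv), imidazole, DMF, 0 °C; then TESCl (1.3 equiv), rt
Reagents that add atoms: tert-butyldimethylsilyl chloride, CC(C)(C)[Si](C)(C)Cl; triethylsilyl chloride, CC[Si](Cl)(CC)CC
Why: Sequential chemoselective silylation in one pot (the more acidic, unhindered phenol reacts first), giving a robust aryl TBS ether and an acid-labile carbinol TES ether that can be removed alone in step 9.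

**Step 7**
Reactants: 12 methyl (S)-2-[4-(TBSO)phenyl]-2-(triethylsilyloxy)acetate
Product: 13 (S)-2-[4-(TBSO)phenyl]-2-(triethylsilyloxy)acetaldehyde
Conditions: DIBAL-H (1.1 equiv), toluene, −78 °C; Rochelle salt
Reagents that add atoms: none
Why: Partial ester reduction by DIBAL-H through the aluminium hemiacetal that is stable at −78 °C, the standard route to O-silyl mandelaldehydes, with the crude aldehyde used at once to keep the α-centre intact.

**Step 8**
Reactants: 13 (S)-2-[4-(TBSO)phenyl]-2-(triethylsilyloxy)acetaldehyde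
Product: 14 (R)-tert-butyldimethyl{4-[1-(triethylsilyloxy)prop-2-yn-1-yl]phenoxy}silane (same spatial arrangement, descriptor changes by CIP ranking only)
Conditions: TMSCHN2, LDA, THF, −78 °C to 0 °C
Reagents that add atoms: trimethylsilyldiazomethane, C[Si](C)(C)C=[N+]=[N-]
Why: Colvin rearrangement (addition of lithiated TMS-diazomethane, Peterson-type loss of silanolate, loss of N2 and 1,2-H shift of the alkylidene carbene), which homologates the aldehyde to the terminal alkyne at low temperature in an aprotic medium that spares aryl TBS and the α-stereocentre.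

**Step 9**
Reactants: 14 (R)-tert-butyldimethyl{4-[1-(triethylsilyloxy)prop-2-yn-1-yl]phenoxy}silane; 4 5-bromo-1,2-bis(TBSO)-3-methoxybenzene
Product: 16 (S)-3-[3,4-bis(TBSO)-5-methoxyphenyl]-1-[4-(TBSO)phenyl]prop-2-yn-1-ol, via TES-protected diarylalkyne 15 (not isolated)
Conditions: PdCl2(PhCN)2 (3 mol%), P(t-Bu)3 (6 mol%), CuI (2 mol%), i-Pr2NH, dioxane, rt; filter, concentrate; PPTS (10 mol%), MeOH, 0 °C
Reagents that add atoms: none
Why: Sonogashira coupling with a bulky electron-rich phosphine that activates the electron-rich aryl bromide at rt, then mild acid methanolysis at silicon that removes only the TES ether without ionising the C–O bond of the stereocentre.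

**Step 10**
Reactants: 16 (S)-3-[3,4-bis(TBSO)-5-methoxyphenyl]-1-[4-(TBSO)phenyl]prop-2-yn-1-ol
Product: 17 (S,Z)-3-[3,4-bis(TBSO)-5-methoxyphenyl]-1-[4-(TBSO)phenyl]-2-(tributylstannyl)prop-2-en-1-ol
Conditions: [Cp*RuCl]4 (2.5 mol%), Bu3SnH (1.1 equiv, slow addition), CH2Cl2, rt
Reagents that add atoms: tributyltin hydride, CCCC[SnH](CCCC)CCCC
Why: Ruthenium-catalysed hydroxyl-directed trans-hydrostannation, in which the O–H···Cl–Ru contact places tin on the alkyne carbon next to the carbinol and H adds anti, so the aryl group ends cis to tin as the hexatriene of step 12 requires.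

**Step 11**
Reactants: 17 (S,Z)-α-stannyl allylic alcohol; 8 (Z)-α-bromochalcone
Product: 18 (2E,3E)-2-[3,4-bis(TBSO)-2-methoxybenzylidene]-4-[3,4-bis(TBSO)-5-methoxyphenyl]-3-{(S)-hydroxy[4-(TBSO)phenyl]methyl}-1-[4-(TBSO)phenyl]but-3-en-1-one
Conditions: Pd(PPh3)4 (10 mol%), CuTC (1.5 equiv), [Bu4N][Ph2PO2] (1.6 equiv), DMF, rt, dark
Reagents that add atoms: none
Why: Copper-assisted, fluoride-free Stille–Migita coupling, which tolerates the free OH and the aryl silyl ethers and proceeds with retention at both alkenyl partners, giving the diene with both aryl groups pointing inward (each cis to the C2–C3 bond).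

**Step 12**
Reactants: 18 (2E,3E)-dienone carbinol
Product: 20 [(1R,2R)-1-[3,4-bis(TBSO)-2-methoxyphenyl]-6,7-bis(TBSO)-3-{(S)-hydroxy[4-(TBSO)phenyl]methyl}-8-methoxy-1,2-dihydronaphthalen-2-yl][4-(TBSO)phenyl]methanone, via 1,8a-dihydronaphthalene 19 (not isolated)
Conditions: hν (365 nm LED), degassed toluene (2 mM), base-washed glass, −20 °C; then dark, 25 °C, 2 h; chromatography on Et3N-deactivated silica
Reagents that add atoms: none
Why: Proposed new method: hydroxyl-relayed, helicity-selective 6π photocyclisation/[1,5]-H shift of a cross-conjugated 2-aroyl-3-(α-hydroxybenzyl)-1,4-diaryl-1,3-diene, in which excitation of the chalcone chromophore closes the hexatriene C8a=C4a–C4=C3–C2=C1 conrotatorily onto the enone β-carbon (new C1–C8a bond) to give the linear push–pull trienone 19, whose C8a–H (cis to H1 because the C1 aryl is the inward substituent) migrates thermally and suprafacially to C2 so that H1 and H2 end cis; the bought (S)-carbinol sets the absolute sense because its O–H···O=C hydrogen bond to the C2 aroyl group and allylic strain (carbinol C–H eclipsing C3=C4, its aryl on the face opposite the aroyl) favour the P-helical diene that leads to (1R,2R), and the minor (1S,2S,S) diastereomer is removable by chromatography; closure next to OMe rather than next to bulky OTBS, closure of the 3-methoxy ring rather than the 2-methoxy ring (only the former gives an acceptor-conjugated intermediate) and a product transparent at 365 nm are built into the substrate; the closest known reaction type is the photocyclisation of (E,E)-bis(arylidene)succinates and fulgides to cis-1-aryl-1,2-dihydronaphthalenes.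

**Step 13**
Reactants: 20 (1R,2R,S)-dihydronaphthalene carbinol
Product: 21 [(1R,2R)-1-[3,4-bis(TBSO)-2-methoxyphenyl]-6,7-bis(TBSO)-8-methoxy-1,2-dihydronaphthalene-2,3-diyl]bis{[4-(TBSO)phenyl]methanone}
Conditions: Dess–Martin periodinane (1.2 equiv), CH2Cl2, 0 °C, 30 min; rapid filtration through neutral silica
Reagents that add atoms: none
Why: Dess–Martin oxidation of the allylic, benzylic alcohol under non-basic, non-hydride-abstracting conditions turns the controlling stereocentre into the C3 aroyl carbonyl without epimerising the now more acidic cis C2–H and without aromatising the ring.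

**Step 14**
Reactants: 21 hexa-O-TBS diketone
Product: 22 [(1R,2R)-1-(3,4-dihydroxy-2-methoxyphenyl)-6,7-dihydroxy-8-methoxy-1,2-dihydronaphthalene-2,3-diyl]bis[(4-hydroxyphenyl)methanone] (CNP0335881.1)
Conditions: Et3N·3HF (2.5 equiv), THF, 0 °C to rt, argon
Reagents that add atoms: none
Why: Fluoride-mediated cleavage of the six aryl silyl ethers in a weakly acidic medium, so no phenoxide or enolate is formed, the kinetic cis C1/C2 relationship survives, the catechols are not air-oxidised and both methyl ethers stay.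

**Compound list**
1 | 5-bromo-2-hydroxy-3-methoxybenzaldehyde | COc1cc(Br)cc(C=O)c1O | starting material
2 | 5-bromo-2-hydroxy-3-methoxyphenyl formate | COc1cc(Br)cc(OC=O)c1O | intermediate
3 | 5-bromo-3-methoxybenzene-1,2-diol | COc1cc(Br)cc(O)c1O | intermediate
4 | 5-bromo-1,2-bis(TBSO)-3-methoxybenzene | COc1cc(Br)cc(O[Si](C)(C)C(C)(C)C)c1O[Si](C)(C)C(C)(C)C | intermediate
5 | licochalcone B | COc1c(/C=C/C(=O)c2ccc(O)cc2)ccc(O)c1O | starting material
6 | tris-O-TBS licochalcone B | COc1c(/C=C/C(=O)c2ccc(O[Si](C)(C)C(C)(C)C)cc2)ccc(O[Si](C)(C)C(C)(C)C)c1O[Si](C)(C)C(C)(C)C | intermediate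
7 | 3-[3,4-bis(TBSO)-2-methoxyphenyl]-2,3-dibromo-1-[4-(TBSO)phenyl]propan-1-one (racemic diastereomer mixture) | COc1c(C(Br)C(Br)C(=O)c2ccc(O[Si](C)(C)C(C)(C)C)cc2)ccc(O[Si](C)(C)C(C)(C)C)c1O[Si](C)(C)C(C)(C)C | intermediate
8 | (Z)-3-[3,4-bis(TBSO)-2-methoxyphenyl]-2-bromo-1-[4-(TBSO)phenyl]prop-2-en-1-one | COc1c(/C=C(\Br)C(=O)c2ccc(O[Si](C)(C)C(C)(C)C)cc2)ccc(O[Si](C)(C)C(C)(C)C)c1O[Si](C)(C)C(C)(C)C | intermediate
9 | (S)-4-hydroxymandelic acid | OC(=O)[C@@H](O)c1ccc(O)cc1 | starting material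
10 | methyl (S)-4-hydroxymandelate | COC(=O)[C@@H](O)c1ccc(O)cc1 | intermediate
11 | methyl (S)-2-hydroxy-2-[4-(TBSO)phenyl]acetate | COC(=O)[C@@H](O)c1ccc(O[Si](C)(C)C(C)(C)C)cc1 | intermediate
12 | methyl (S)-2-[4-(TBSO)phenyl]-2-(triethylsilyloxy)acetate | COC(=O)[C@@H](O[Si](CC)(CC)CC)c1ccc(O[Si](C)(C)C(C)(C)C)cc1 | intermediate
13 | (S)-2-[4-(TBSO)phenyl]-2-(triethylsilyloxy)acetaldehyde | O=C[C@@H](O[Si](CC)(CC)CC)c1ccc(O[Si](C)(C)C(C)(C)C)cc1 | intermediate
14 | (R)-tert-butyldimethyl{4-[1-(triethylsilyloxy)prop-2-yn-1-yl]phenoxy}silane | C#C[C@@H](O[Si](CC)(CC)CC)c1ccc(O[Si](C)(C)C(C)(C)C)cc1 | intermediate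
15 | (S)-TES ether of 16 | COc1cc(C#C[C@@H](O[Si](CC)(CC)CC)c2ccc(O[Si](C)(C)C(C)(C)C)cc2)cc(O[Si](C)(C)C(C)(C)C)c1O[Si](C)(C)C(C)(C)C | intermediate
16 | (S)-3-[3,4-bis(TBSO)-5-methoxyphenyl]-1-[4-(TBSO)phenyl]prop-2-yn-1-ol | COc1cc(C#C[C@@H](O)c2ccc(O[Si](C)(C)C(C)(C)C)cc2)cc(O[Si](C)(C)C(C)(C)C)c1O[Si](C)(C)C(C)(C)C | intermediate
17 | (S,Z)-3-[3,4-bis(TBSO)-5-methoxyphenyl]-1-[4-(TBSO)phenyl]-2-(tributylstannyl)prop-2-en-1-ol | COc1cc(/C=C(/[C@@H](O)c2ccc(O[Si](C)(C)C(C)(C)C)cc2)[Sn](CCCC)(CCCC)CCCC)cc(O[Si](C)(C)C(C)(C)C)c1O[Si](C)(C)C(C)(C)C | intermediate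
18 | (2E,3E)-2-[3,4-bis(TBSO)-2-methoxybenzylidene]-4-[3,4-bis(TBSO)-5-methoxyphenyl]-3-{(S)-hydroxy[4-(TBSO)phenyl]methyl}-1-[4-(TBSO)phenyl]but-3-en-1-one | COc1cc(/C=C(/[C@@H](O)c2ccc(O[Si](C)(C)C(C)(C)C)cc2)\C(=C/c2ccc(O[Si](C)(C)C(C)(C)C)c(O[Si](C)(C)C(C)(C)C)c2OC)C(=O)c2ccc(O[Si](C)(C)C(C)(C)C)cc2)cc(O[Si](C)(C)C(C)(C)C)c1O[Si](C)(C)C(C)(C)C | intermediate
19 | [(1S,8aS)-1-[3,4-bis(TBSO)-2-methoxyphenyl]-6,7-bis(TBSO)-3-{(S)-hydroxy[4-(TBSO)phenyl]methyl}-8-methoxy-1,8a-dihydronaphthalen-2-yl][4-(TBSO)phenyl]methanone (H1 and H8a cis) | COc1c([C@@H]2[C@@H]3C(OC)=C(O[Si](C)(C)C(C)(C)C)C(O[Si](C)(C)C(C)(C)C)=CC3=CC([C@@H](O)c3ccc(O[Si](C)(C)C(C)(C)C)cc3)=C2C(=O)c2ccc(O[Si](C)(C)C(C)(C)C)cc2)ccc(O[Si](C)(C)C(C)(C)C)c1O[Si](C)(C)C(C)(C)C | intermediate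
20 | [(1R,2R)-1-[3,4-bis(TBSO)-2-methoxyphenyl]-6,7-bis(TBSO)-3-{(S)-hydroxy[4-(TBSO)phenyl]methyl}-8-methoxy-1,2-dihydronaphthalen-2-yl][4-(TBSO)phenyl]methanone | COc1c([C@@H]2c3c(cc(O[Si](C)(C)C(C)(C)C)c(O[Si](C)(C)C(C)(C)C)c3OC)C=C([C@@H](O)c3ccc(O[Si](C)(C)C(C)(C)C)cc3)[C@@H]2C(=O)c2ccc(O[Si](C)(C)C(C)(C)C)cc2)ccc(O[Si](C)(C)C(C)(C)C)c1O[Si](C)(C)C(C)(C)C | intermediate
21 | [(1R,2R)-1-[3,4-bis(TBSO)-2-methoxyphenyl]-6,7-bis(TBSO)-8-methoxy-1,2-dihydronaphthalene-2,3-diyl]bis{[4-(TBSO)phenyl]methanone} | COc1c([C@@H]2c3c(cc(O[Si](C)(C)C(C)(C)C)c(O[Si](C)(C)C(C)(C)C)c3OC)C=C(C(=O)c3ccc(O[Si](C)(C)C(C)(C)C)cc3)[C@@H]2C(=O)c2ccc(O[Si](C)(C)C(C)(C)C)cc2)ccc(O[Si](C)(C)C(C)(C)C)c1O[Si](C)(C)C(C)(C)C | intermediate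
22 | [(1R,2R)-1-(3,4-dihydroxy-2-methoxyphenyl)-6,7-dihydroxy-8-methoxy-1,2-dihydronaphthalene-2,3-diyl]bis[(4-hydroxyphenyl)methanone] | COc1c([C@@H]2c3c(cc(O)c(O)c3OC)C=C(C(=O)c3ccc(O)cc3)[C@@H]2C(=O)c2ccc(O)cc2)ccc(O)c1O | target

**Step count**
- Total step count: 14.
- Longest linear sequence: 10 steps (9 to 22, steps 5–14).

**Steps most likely to fail**

Step 12 (the new photochemical cascade).
- Light may isomerise C1=C2, and the isomer with the C1 aryl pointing outward would give the 1,2-trans series.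
- Some closure may occur next to OTBS or through the 2-methoxy ring.
- The helicity control by the carbinol may be only modest.
- Fallback with known chemistry: set out from 18 and heat it in degassed mesitylene at about 160 °C.
  - The thermal disrotatory 6π closure with [1,5]-H shift known for fulgides and bis(arylidene)succinates gives the 1,2-trans series. From it the (1R,2S)-trans alcohol F1 is separated from its (1S,2R,S) diastereomer by chromatography.
  - Dess–Martin oxidation gives the (1R,2S)-trans diketone F2.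
  - Deprotonation at C2 (LiHMDS, THF, −78 °C) and kinetic protonation of the extended enolate by a bulky phenol inverts C2. The proton arrives from the face opposite the pseudo-axial C1 aryl group, the enolate-quench tactic known from the picropodophyllin to podophyllotoxin epimerisation. The sequence comes back to the route at 21.

Step 11 (Stille coupling of two hindered alkenyl partners).
- Protodestannylation may compete. The product carbinol may close reversibly onto the ketone as a lactol.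
- Fallback: reverse the polarity of the coupling. Set out from 17 and 8.
  - Iododestannylation of 17 (I2, CH2Cl2, 0 °C, retention) gives the (S,Z)-alkenyl iodide F3.
  - Miyaura borylation of 8 (B2pin2, PdCl2(dppf), KOAc, dioxane) gives the (E)-α-(pinacolboryl)chalcone F4.
  - Suzuki–Miyaura coupling of the two (PdCl2(dppf), K3PO4, THF–H2O, rt) proceeds with retention and comes back at 18.

Step 8 (Colvin homologation).
- The basic lithiated diazo reagent may enolise the α-aryl-α-silyloxy aldehyde and erode the only bought stereocentre.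
- Fallback: set out from 13 and use a carbonyl olefination that is not basic.
  - Ramirez olefination (CBr4, PPh3, Zn, CH2Cl2, 0 °C) gives the (R)-1,1-dibromoalkene F5.
  - F5 no longer has an enolisable α-carbonyl proton. It is converted by n-BuLi (2.1 equiv, THF, −78 °C; Fritsch–Buttenberg–Wiechell step of the Corey–Fuchs sequence, then water) into the alkyne, coming back at 14.

**Further compounds**
F1 | step 12 | [(1R,2S)-1-[3,4-bis(TBSO)-2-methoxyphenyl]-6,7-bis(TBSO)-3-{(S)-hydroxy[4-(TBSO)phenyl]methyl}-8-methoxy-1,2-dihydronaphthalen-2-yl][4-(TBSO)phenyl]methanone | COc1c([C@@H]2c3c(cc(O[Si](C)(C)C(C)(C)C)c(O[Si](C)(C)C(C)(C)C)c3OC)C=C([C@@H](O)c3ccc(O[Si](C)(C)C(C)(C)C)cc3)[C@H]2C(=O)c2ccc(O[Si](C)(C)C(C)(C)C)cc2)ccc(O[Si](C)(C)C(C)(C)C)c1O[Si](C)(C)C(C)(C)C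
F2 | step 12 | [(1R,2S)-1-[3,4-bis(TBSO)-2-methoxyphenyl]-6,7-bis(TBSO)-8-methoxy-1,2-dihydronaphthalene-2,3-diyl]bis{[4-(TBSO)phenyl]methanone} | COc1c([C@@H]2c3c(cc(O[Si](C)(C)C(C)(C)C)c(O[Si](C)(C)C(C)(C)C)c3OC)C=C(C(=O)c3ccc(O[Si](C)(C)C(C)(C)C)cc3)[C@H]2C(=O)c2ccc(O[Si](C)(C)C(C)(C)C)cc2)ccc(O[Si](C)(C)C(C)(C)C)c1O[Si](C)(C)C(C)(C)C
F3 | step 11 | (S,Z)-3-[3,4-bis(TBSO)-5-methoxyphenyl]-2-iodo-1-[4-(TBSO)phenyl]prop-2-en-1-ol | COc1cc(/C=C(/[C@@H](O)c2ccc(O[Si](C)(C)C(C)(C)C)cc2)I)cc(O[Si](C)(C)C(C)(C)C)c1O[Si](C)(C)C(C)(C)C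
F4 | step 11 | (E)-3-[3,4-bis(TBSO)-2-methoxyphenyl]-2-(4,4,5,5-tetramethyl-1,3,2-dioxaborolan-2-yl)-1-[4-(TBSO)phenyl]prop-2-en-1-one | COc1c(/C=C(\B2OC(C)(C)C(C)(C)O2)C(=O)c2ccc(O[Si](C)(C)C(C)(C)C)cc2)ccc(O[Si](C)(C)C(C)(C)C)c1O[Si](C)(C)C(C)(C)C
F5 | step 8 | (R)-tert-butyl{4-[3,3-dibromo-1-(triethylsilyloxy)prop-2-en-1-yl]phenoxy}dimethylsilane | BrC(Br)=C[C@@H](O[Si](CC)(CC)CC)c1ccc(O[Si](C)(C)C(C)(C)C)cc1
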